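**Plan**

- Retrosynthesis: the butenolide is cut at C17=C18 (ring-closing metathesis) and at the C16–O acyl bond; the side chain is cut at C12–C13 (copper-catalysed anti-carbomagnesiation of a 2-alkyn-1-ol by the C11–C12 Grignard reagent).
- A formyl group is then put back on C6, and C5–C10 and C6–C7 are cut together by an intramolecular Diels–Alder reaction of an acyclic trienal.
- Enabling feature: ring B is a cyclohexene whose C8=C9 alkene is tetrasubstituted and adjoins quaternary C10, so C7=C8–C9=C10 is a complete diene, C5=C6 an enal dienophile, and ring A (C1–C4) the tether.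
- Forward order: acyclic trienal, then rings A and B in one step, decarbonylation, attachment of C13–C20 at C12, enal, and the butenolide ring last.
- Stereochemistry: C5 and C10 come from the chiral imidazolidinone and the anti transition state acting on an (E)-C9=C10 bond made by syn-carbomagnesiation; (E)-C13=C14 comes from the anti-carbomagnesiation; C16 (R) comes from a chiral phosphoric acid propargylation.

Key step: step 9

Numbering used: decalin C1–C10 (C4 gem-dimethyl, C5 ring-fusion CH, C10 quaternary), chain C11, C12, C13 (bears CHO), C14, C15, C16 (lactone CH–O), C17 (bears C20H2OH), C18, C19 (lactone C=O).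

Assumption: (R)-TRIP is taken to direct the allenylboronate to the Re face of the aldehyde, as in its allylborations; if the opposite sense were found, (S)-TRIP would be used with no other change.

**Route**

Step 1
Reactants: 1 but-3-yn-1-ol; 2 1-bromo-3-chloropropane
Product: 4 7-chlorohept-3-yn-1-ol, via dilithio but-3-yn-1-ol 3 (not isolated)
Conditions: n-BuLi (2.1 equiv), THF/DMPU, −78 → 0 °C; then 2, −78 °C → rt; H2O
Reagents that add atoms: none
Why: Double deprotonation gives the alkoxide–acetylide 3, whose carbon terminus displaces bromide in preference to chloride (acetylide SN2 alkylation), forming C1–C10 and leaving the chloride as the handle for step 4.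

Step 2
Reactants: 4 7-chlorohept-3-yn-1-ol
Product: 6 (E)-7-chloro-3-iodo-4-methylhept-3-en-1-ol, via alkenylmagnesium alkoxide 5 (not isolated)
Conditions: MeMgBr (5 equiv), Fe(acac)3 (15 mol%), THF, 0 °C; then I2, THF, −78 → 0 °C; aq. Na2S2O3
Reagents that add atoms: methylmagnesium bromide (C[Mg]Br); iodine (II)
Why: Alkoxide-directed iron-catalysed syn-carbomagnesiation of a homopropargylic alcohol should place the methyl group on the distal alkyne carbon (C10) and magnesium on the proximal one (C9), and iodinolysis of 5 with retention then fixes the tetrasubstituted alkene with methyl cis to iodine.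

Step 3
Reactants: 6 (E)-7-chloro-3-iodo-4-methylhept-3-en-1-ol; 7 4,4,5,5-tetramethyl-2-(prop-1-en-2-yl)-1,3,2-dioxaborolane
Product: 8 (E)-7-chloro-4-methyl-3-(prop-1-en-2-yl)hept-3-en-1-ol
Conditions: Pd(dppf)Cl2 (5 mol%), K3PO4, 1,4-dioxane/H2O, 80 °C
Reagents that add atoms: none
Why: Suzuki–Miyaura coupling of an alkenyl iodide with an alkenylboronate goes with retention of geometry, so the C8–C9 bond forms with the C10 methyl cis to the isopropenyl group, and the free hydroxyl and the alkyl chloride are tolerated.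

Step 4
Reactants: 8 (E)-7-chloro-4-methyl-3-(prop-1-en-2-yl)hept-3-en-1-ol; 9 isobutyronitrile
Product: 10 (E)-7-(2-hydroxyethyl)-2,2,6,8-tetramethylnona-6,8-dienenitrile
Conditions: 9 (3 equiv), LDA (3.1 equiv), THF, −78 °C; then 8, −78 °C → rt; H2O
Reagents that add atoms: none
Why: SN2 alkylation of the lithiated tertiary nitrile by the primary chloride forms C3–C4 and brings in the gem-dimethyl carbon, the hydroxyl being carried as its lithium alkoxide, which is far less nucleophilic toward the chloride than the nitrile anion.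

Step 5
Reactants: 10 (E)-7-(2-hydroxyethyl)-2,2,6,8-tetramethylnona-6,8-dienenitrile
Product: 11 (E)-7-(2-chloroethyl)-2,2,6,8-tetramethylnona-6,8-dienenitrile
Conditions: PPh3, NCS (premixed), CH2Cl2, 0 °C → rt
Reagents that add atoms: N-chlorosuccinimide (ClN1C(=O)CCC1=O)
Why: Appel-type chlorination through the alkoxyphosphonium salt converts the primary alcohol by SN2 into the chloride that later becomes the Grignard carbon C12, and premixing the reagents keeps electrophilic chlorine away from the diene.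

Step 6
Reactants: 11 (E)-7-(2-chloroethyl)-2,2,6,8-tetramethylnona-6,8-dienenitrile
Product: 13 (E)-7-(2-chloroethyl)-2,2,6,8-tetramethylnona-6,8-dienal, via aluminium aldimine 12 (not isolated)
Conditions: DIBAL-H (1.2 equiv), CH2Cl2, −78 °C; then 10% aq. tartaric acid, rt
Reagents that add atoms: water (O)
Why: DIBAL-H adds once to the hindered nitrile to give the aluminium aldimine 12, which is not reduced further and is hydrolysed to the aldehyde on acidic work-up (partial nitrile reduction).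

Step 7
Reactants: 13 (E)-7-(2-chloroethyl)-2,2,6,8-tetramethylnona-6,8-dienal; 14 diethyl {2-[methoxy(methyl)amino]-2-oxoethyl}phosphonate
Product: 15 (2E,8E)-9-(2-chloroethyl)-N-methoxy-N,4,4,8,10-pentamethylundeca-2,8,10-trienamide
Conditions: 14, NaH, THF, 0 °C; then 13, 0 °C → rt
Reagents that add atoms: none
Why: Horner–Wadsworth–Emmons olefination of the non-enolisable α-quaternary aldehyde with the stabilised phosphonate anion should give the (E)-C5=C6 alkene.

Step 8
Reactants: 15 (2E,8E)-9-(2-chloroethyl)-N-methoxy-N,4,4,8,10-pentamethylundeca-2,8,10-trienamide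
Product: 17 (2E,8E)-9-(2-chloroethyl)-4,4,8,10-tetramethylundeca-2,8,10-trienal, via aluminium hemiaminal 16 (not isolated)
Conditions: DIBAL-H (1.3 equiv), THF, −78 °C; aq. Rochelle salt
Reagents that add atoms: none
Why: The chelated tetrahedral adduct 16 of the N-methoxy-N-methylamide persists at −78 °C and releases the enal only on work-up, so over-reduction and 1,4-reduction are avoided (reduction of an N-methoxy-N-methylamide to the aldehyde).

Step 9
Reactants: 17 (2E,8E)-9-(2-chloroethyl)-4,4,8,10-tetramethylundeca-2,8,10-trienal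
Product: 20 (1S,4aS,8aS)-4-(2-chloroethyl)-3,4a,8,8-tetramethyl-1,2,4a,5,6,7,8,8a-octahydronaphthalene-1-carbaldehyde, via trienal iminium triflate 18 (not isolated), via cycloadduct iminium triflate 19 (not isolated)
Conditions: (2S,5S)-5-benzyl-2-tert-butyl-3-methylimidazolidin-4-one (20 mol%), TfOH (20 mol%), MeCN/H2O (98:2), 0 °C → rt
Reagents that add atoms: water (O), which supplies the aldehyde oxygen when 19 is hydrolysed
Why: Proposed new method: the amine condenses with 17 to the (E)-iminium ion 18, whose lowered LUMO lets the trialkylated diene C7=C8–C9=C10 add across C5=C6 in a concerted, asynchronous [4+2] process, after which hydrolysis of 19 releases 20 and the catalyst. The closest known reaction type is the imidazolidinone-catalysed enantioselective intramolecular Diels–Alder reaction of 2,8,10-trienals to trans-decalins, which has not been shown for a diene terminus that is fully substituted and becomes a quaternary carbon. Ring B closes as the new cyclohexene by formation of C5–C10 and C6–C7, and ring A closes in the same event as the six-membered carbocycle completed by the C5–C10 bond across the C4–C3–C2–C1 tether, which adopts a chair and is preorganised by the C4 gem-dimethyl group (Thorpe–Ingold effect). C5 is set by the catalyst, whose benzyl and tert-butyl groups cover one face of the s-trans iminium ion so that the diene adds to the Si face of C5 (5S). C10 follows from the anti transition state (formyl endo, tether exo) together with the (E)-C9=C10 geometry, which places the tether outside and the methyl inside and so puts C5–H trans to the C10 methyl (10S, trans fusion), while C6 follows from the (E)-dienophile (formyl cis to C5–H) and is removed in step 10. The step needs enantiofacial and anti/syn selectivity, the first secured by the catalyst and the second by the (E)-enal with its terminal activating group and the chair-like four-carbon tether, and the tether itself fixes the regiochemistry.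

Step 10
Reactants: 20 (1S,4aS,8aS)-4-(2-chloroethyl)-3,4a,8,8-tetramethyl-1,2,4a,5,6,7,8,8a-octahydronaphthalene-1-carbaldehyde
Product: 21 (4aS,8aS)-5-(2-chloroethyl)-1,1,4a,6-tetramethyl-1,2,3,4,4a,7,8,8a-octahydronaphthalene
Conditions: RhCl(PPh3)3 (1.1 equiv), xylene, 130 °C
Reagents that add atoms: none
Why: Tsuji–Wilkinson decarbonylation (oxidative addition of the formyl C–H bond to Rh(I), CO extrusion, C–H reductive elimination) replaces the formyl group by hydrogen so that C6 becomes a methylene, and the alkyl chloride and the tetrasubstituted alkene should be inert.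

Step 11
Reactants: 22 2-methylidenepropane-1,3-diol
Product: 23 2-{[(tert-butyldimethylsilyl)oxy]methyl}prop-2-en-1-ol
Conditions: NaH (1.0 equiv), THF, 0 °C; then TBSCl (1.0 equiv), rt
Reagents that add atoms: tert-butyldimethylsilyl chloride (CC(C)(C)[Si](C)(C)Cl)
Why: O-Silylation of the monosodium alkoxide of a symmetrical diol should stop at the mono ether because the sparingly soluble monoalkoxide reacts as it forms (monosilylation of a symmetrical diol).

Step 12
Reactants: 23 2-{[(tert-butyldimethylsilyl)oxy]methyl}prop-2-en-1-ol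
Product: 24 2-{[(tert-butyldimethylsilyl)oxy]methyl}prop-2-enal
Conditions: MnO2 (excess), CH2Cl2, rt
Reagents that add atoms: none
Why: MnO2 oxidises allylic alcohols selectively to enals under neutral conditions that leave the silyl ether untouched (allylic oxidation).

Step 13
Reactants: 24 2-{[(tert-butyldimethylsilyl)oxy]methyl}prop-2-enal; 25 4,4,5,5-tetramethyl-2-(propa-1,2-dien-1-yl)-1,3,2-dioxaborolane
Product: 27 (3R)-2-{[(tert-butyldimethylsilyl)oxy]methyl}hex-1-en-5-yn-3-ol, via O-boryl ether 26 (not isolated)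
Conditions: (R)-TRIP (5 mol%), 4 Å MS, toluene, −20 °C; aqueous work-up
Reagents that add atoms: none
Why: Chiral phosphoric acid-catalysed propargylboration through a closed six-membered transition state (SE2′ transfer from the allenylboronate) forms C15–C16, and the catalyst, bound to the boronate oxygen and the formyl hydrogen, should direct attack to the Re face of the aldehyde, which sets C16 as R.

Step 14
Reactants: 27 (3R)-2-{[(tert-butyldimethylsilyl)oxy]methyl}hex-1-en-5-yn-3-ol
Product: 28 (3R)-2-{[(tert-butyldimethylsilyl)oxy]methyl}-3-[(triethylsilyl)oxy]hex-1-en-5-yne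
Conditions: TESCl, imidazole, CH2Cl2, 0 °C → rt
Reagents that add atoms: chlorotriethylsilane (CC[Si](Cl)(CC)CC)
Why: Imidazole-promoted silylation masks the secondary alcohol for the organometallic steps with a group that can later be removed in the presence of the TBS ether (silyl ether protection).

Step 15
Reactants: 28 (3R)-2-{[(tert-butyldimethylsilyl)oxy]methyl}-3-[(triethylsilyl)oxy]hex-1-en-5-yne
Product: 30 (5R)-6-{[(tert-butyldimethylsilyl)oxy]methyl}-5-[(triethylsilyl)oxy]hept-6-en-2-yn-1-ol, via lithium acetylide 29 (not isolated)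
Conditions: n-BuLi (1.05 equiv), THF, −78 °C; (CH2O)n, −78 °C → rt; H2O
Reagents that add atoms: formaldehyde, used as paraformaldehyde (C=O)
Why: Deprotonation of the terminal alkyne and 1,2-addition of the acetylide 29 to formaldehyde install the propargylic hydroxymethyl group, which becomes the enal carbon and directs the next step.

Step 16
Reactants: 21 (4aS,8aS)-5-(2-chloroethyl)-1,1,4a,6-tetramethyl-1,2,3,4,4a,7,8,8a-octahydronaphthalene; 30 (5R)-6-{[(tert-butyldimethylsilyl)oxy]methyl}-5-[(triethylsilyl)oxy]hept-6-en-2-yn-1-ol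
Product: 34 (2E,5R)-6-{[(tert-butyldimethylsilyl)oxy]methyl}-2-{2-[(4aS,8aS)-2,5,5,8a-tetramethyl-3,4,4a,5,6,7,8,8a-octahydronaphthalen-1-yl]ethyl}-5-[(triethylsilyl)oxy]hepta-2,6-dien-1-ol, via Grignard reagent 31 (not isolated), via bromomagnesium alkoxide 32 (not isolated), via oxamagnesacycle 33 (not isolated)
Conditions: 21 (1.4 equiv), Mg (activated, cat. BrCH2CH2Br), THF, reflux; separately 30, EtMgBr (1.0 equiv), THF, 0 °C; combine, CuI (15 mol%), THF, −10 °C → rt; H2O
Reagents that add atoms: none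
Why: Copper-catalysed anti-carbomagnesiation of a 2-alkyn-1-ol places magnesium on the distal alkyne carbon (C14) within the five-membered chelate 33 and the alkyl group of 31 on the proximal carbon (C13) trans to it, so protonation should give the trisubstituted alkene with the new C12–C13 bond cis to C15, the (E)-geometry required for the enal.

Step 17
Reactants: 34 (2E,5R)-6-{[(tert-butyldimethylsilyl)oxy]methyl}-2-{2-[(4aS,8aS)-2,5,5,8a-tetramethyl-3,4,4a,5,6,7,8,8a-octahydronaphthalen-1-yl]ethyl}-5-[(triethylsilyl)oxy]hepta-2,6-dien-1-ol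
Product: 35 (2E,5R)-6-{[(tert-butyldimethylsilyl)oxy]methyl}-2-{2-[(4aS,8aS)-2,5,5,8a-tetramethyl-3,4,4a,5,6,7,8,8a-octahydronaphthalen-1-yl]ethyl}-5-[(triethylsilyl)oxy]hepta-2,6-dienal
Conditions: MnO2 (excess), CH2Cl2, rt
Reagents that add atoms: none
Why: MnO2 oxidation of the primary allylic alcohol should give the (E)-enal without touching the silyl ethers or the alkene geometry (allylic oxidation).

Step 18
Reactants: 35 (2E,5R)-6-{[(tert-butyldimethylsilyl)oxy]methyl}-2-{2-[(4aS,8aS)-2,5,5,8a-tetramethyl-3,4,4a,5,6,7,8,8a-octahydronaphthalen-1-yl]ethyl}-5-[(triethylsilyl)oxy]hepta-2,6-dienal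
Product: 36 (2E,5R)-6-{[(tert-butyldimethylsilyl)oxy]methyl}-5-hydroxy-2-{2-[(4aS,8aS)-2,5,5,8a-tetramethyl-3,4,4a,5,6,7,8,8a-octahydronaphthalen-1-yl]ethyl}hepta-2,6-dienal
Conditions: AcOH/THF/H2O (3:1:1), rt
Reagents that add atoms: none
Why: Acid-catalysed solvolysis cleaves the triethylsilyl ether much faster than the primary TBS ether (selective desilylation), freeing only the C16 hydroxyl.

Step 19
Reactants: 36 (2E,5R)-6-{[(tert-butyldimethylsilyl)oxy]methyl}-5-hydroxy-2-{2-[(4aS,8aS)-2,5,5,8a-tetramethyl-3,4,4a,5,6,7,8,8a-octahydronaphthalen-1-yl]ethyl}hepta-2,6-dienal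
Product: 37 (3R,5E)-2-{[(tert-butyldimethylsilyl)oxy]methyl}-6-formyl-8-[(4aS,8aS)-2,5,5,8a-tetramethyl-3,4,4a,5,6,7,8,8a-octahydronaphthalen-1-yl]octa-1,5-dien-3-yl prop-2-enoate
Conditions: acryloyl chloride, i-Pr2NEt, CH2Cl2, −78 → −20 °C
Reagents that add atoms: acryloyl chloride (C=CC(=O)Cl)
Why: O-Acylation of the secondary allylic alcohol with an acid chloride and a hindered amine at low temperature should install the acrylate (C18, C19) without γ-deprotonation of the enal.

Step 20
Reactants: 37 (3R,5E)-2-{[(tert-butyldimethylsilyl)oxy]methyl}-6-formyl-8-[(4aS,8aS)-2,5,5,8a-tetramethyl-3,4,4a,5,6,7,8,8a-octahydronaphthalen-1-yl]octa-1,5-dien-3-yl prop-2-enoate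
Product: 38 (2E)-4-[(2R)-3-{[(tert-butyldimethylsilyl)oxy]methyl}-5-oxo-2,5-dihydrofuran-2-yl]-2-{2-[(4aS,8aS)-2,5,5,8a-tetramethyl-3,4,4a,5,6,7,8,8a-octahydronaphthalen-1-yl]ethyl}but-2-enal
Conditions: second-generation Ru benzylidene metathesis catalyst (H2IMes/PCy3, 10 mol%), CH2Cl2 (5 mM), 40 °C
Reagents that add atoms: none
Why: Ring-closing metathesis between the acrylate and the 1,1-disubstituted alkene closes the five-membered butenolide at C17=C18 with loss of ethene, while the electron-poor trisubstituted enal alkene and the tetrasubstituted ring alkene should not take part.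

Step 21
Reactants: 38 (2E)-4-[(2R)-3-{[(tert-butyldimethylsilyl)oxy]methyl}-5-oxo-2,5-dihydrofuran-2-yl]-2-{2-[(4aS,8aS)-2,5,5,8a-tetramethyl-3,4,4a,5,6,7,8,8a-octahydronaphthalen-1-yl]ethyl}but-2-enal
Product: 39 (2E)-4-[(2R)-3-(hydroxymethyl)-5-oxo-2,5-dihydrofuran-2-yl]-2-{2-[(4aS,8aS)-2,5,5,8a-tetramethyl-3,4,4a,5,6,7,8,8a-octahydronaphthalen-1-yl]ethyl}but-2-enal
Conditions: HF·pyridine, pyridine, THF, 0 °C → rt
Reagents that add atoms: none
Why: Fluoride cleavage of the primary TBS ether under buffered, weakly acidic conditions (desilylation) should spare the enal and the base-sensitive butenolide.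

**Compound list**

1 | but-3-yn-1-ol | C#CCCO | starting material
2 | 1-bromo-3-chloropropane | ClCCCBr | starting material
3 | dilithio but-3-yn-1-ol (lithium 4-lithiobut-3-yn-1-olate) | [Li]C#CCCO[Li] | intermediate
4 | 7-chlorohept-3-yn-1-ol | OCCC#CCCCCl | intermediate
5 | alkenylmagnesium alkoxide, (E)-3-(5-chloropentan-2-ylidene)-1,2-oxamagnesolane (Mg cis to the new methyl) | ClCCC/C(C)=C1\CCO[Mg]1 | intermediate
6 | (E)-7-chloro-3-iodo-4-methylhept-3-en-1-ol | ClCCC/C(C)=C(\CCO)I | intermediate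
7 | 4,4,5,5-tetramethyl-2-(prop-1-en-2-yl)-1,3,2-dioxaborolane | CC(=C)B1OC(C)(C)C(C)(C)O1 | starting material
8 | (E)-7-chloro-4-methyl-3-(prop-1-en-2-yl)hept-3-en-1-ol | ClCCC/C(C)=C(\CCO)C(C)=C | intermediate
9 | isobutyronitrile | CC(C)C#N | starting material
10 | (E)-7-(2-hydroxyethyl)-2,2,6,8-tetramethylnona-6,8-dienenitrile | N#CC(C)(C)CCC/C(C)=C(\CCO)C(C)=C | intermediate
11 | (E)-7-(2-chloroethyl)-2,2,6,8-tetramethylnona-6,8-dienenitrile | N#CC(C)(C)CCC/C(C)=C(\CCCl)C(C)=C | intermediate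
12 | aluminium aldimine, N-(diisobutylalumanyl)imine of 13 | CC(C)C[Al](CC(C)C)N=CC(C)(C)CCC/C(C)=C(\CCCl)C(C)=C | intermediate
13 | (E)-7-(2-chloroethyl)-2,2,6,8-tetramethylnona-6,8-dienal | O=CC(C)(C)CCC/C(C)=C(\CCCl)C(C)=C | intermediate
14 | diethyl {2-[methoxy(methyl)amino]-2-oxoethyl}phosphonate | CCOP(=O)(OCC)CC(=O)N(C)OC | starting material
15 | (2E,8E)-9-(2-chloroethyl)-N-methoxy-N,4,4,8,10-pentamethylundeca-2,8,10-trienamide | CON(C)C(=O)/C=C/C(C)(C)CCC/C(C)=C(\CCCl)C(C)=C | intermediate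
16 | aluminium hemiaminal, O-diisobutylalumanyl adduct of 15 | CON(C)C(O[Al](CC(C)C)CC(C)C)/C=C/C(C)(C)CCC/C(C)=C(\CCCl)C(C)=C | intermediate
17 | (2E,8E)-9-(2-chloroethyl)-4,4,8,10-tetramethylundeca-2,8,10-trienal | O=C/C=C/C(C)(C)CCC/C(C)=C(\CCCl)C(C)=C | intermediate
18 | trienal iminium triflate, from 17 and the (2S,5S)-imidazolidinone | CN1[C@@H](C(C)(C)C)[N+](=C/C=C/C(C)(C)CCC/C(C)=C(\CCCl)C(C)=C)[C@@H](Cc2ccccc2)C1=O.[O-]S(=O)(=O)C(F)(F)F | intermediate
19 | cycloadduct iminium triflate, iminium ion of 20 with the (2S,5S)-imidazolidinone | CC1=C(CCCl)[C@@]2(C)CCCC(C)(C)[C@@H]2[C@@H](C=[N+]3[C@H](C(C)(C)C)N(C)C(=O)[C@@H]3Cc4ccccc4)C1.[O-]S(=O)(=O)C(F)(F)F | intermediate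
20 | (1S,4aS,8aS)-4-(2-chloroethyl)-3,4a,8,8-tetramethyl-1,2,4a,5,6,7,8,8a-octahydronaphthalene-1-carbaldehyde | CC1=C(CCCl)[C@@]2(C)CCCC(C)(C)[C@@H]2[C@@H](C=O)C1 | intermediate
21 | (4aS,8aS)-5-(2-chloroethyl)-1,1,4a,6-tetramethyl-1,2,3,4,4a,7,8,8a-octahydronaphthalene | CC1=C(CCCl)[C@@]2(C)CCCC(C)(C)[C@@H]2CC1 | intermediate
22 | 2-methylidenepropane-1,3-diol | C=C(CO)CO | starting material
23 | 2-{[(tert-butyldimethylsilyl)oxy]methyl}prop-2-en-1-ol | C=C(CO)CO[Si](C)(C)C(C)(C)C | intermediate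
24 | 2-{[(tert-butyldimethylsilyl)oxy]methyl}prop-2-enal | C=C(C=O)CO[Si](C)(C)C(C)(C)C | intermediate
25 | 4,4,5,5-tetramethyl-2-(propa-1,2-dien-1-yl)-1,3,2-dioxaborolane | C=C=CB1OC(C)(C)C(C)(C)O1 | starting material
26 | O-boryl ether, pinacolboryl ether of 27 | C#CC[C@@H](OB1OC(C)(C)C(C)(C)O1)C(=C)CO[Si](C)(C)C(C)(C)C | intermediate
27 | (3R)-2-{[(tert-butyldimethylsilyl)oxy]methyl}hex-1-en-5-yn-3-ol | C#CC[C@@H](O)C(=C)CO[Si](C)(C)C(C)(C)C | intermediate
28 | (3R)-2-{[(tert-butyldimethylsilyl)oxy]methyl}-3-[(triethylsilyl)oxy]hex-1-en-5-yne | C#CC[C@@H](O[Si](CC)(CC)CC)C(=C)CO[Si](C)(C)C(C)(C)C | intermediate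
29 | lithium acetylide of 28 | [Li]C#CC[C@@H](O[Si](CC)(CC)CC)C(=C)CO[Si](C)(C)C(C)(C)C | intermediate
30 | (5R)-6-{[(tert-butyldimethylsilyl)oxy]methyl}-5-[(triethylsilyl)oxy]hept-6-en-2-yn-1-ol | OCC#CC[C@@H](O[Si](CC)(CC)CC)C(=C)CO[Si](C)(C)C(C)(C)C | intermediate
31 | Grignard reagent, chloro{2-[(4aS,8aS)-2,5,5,8a-tetramethyl-3,4,4a,5,6,7,8,8a-octahydronaphthalen-1-yl]ethyl}magnesium | CC1=C(CC[Mg]Cl)[C@@]2(C)CCCC(C)(C)[C@@H]2CC1 | intermediate
32 | bromomagnesium alkoxide of 30 | Br[Mg]OCC#CC[C@@H](O[Si](CC)(CC)CC)C(=C)CO[Si](C)(C)C(C)(C)C | intermediate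
33 | oxamagnesacycle, 2,5-dihydro-1,2-oxamagnesole carrying the decalinylethyl group at C4 and the C15–C20 chain at C3 | CC1=C(CCC3=C(C[C@@H](O[Si](CC)(CC)CC)C(=C)CO[Si](C)(C)C(C)(C)C)[Mg]OC3)[C@@]2(C)CCCC(C)(C)[C@@H]2CC1 | intermediate
34 | (2E,5R)-6-{[(tert-butyldimethylsilyl)oxy]methyl}-2-{2-[(4aS,8aS)-2,5,5,8a-tetramethyl-3,4,4a,5,6,7,8,8a-octahydronaphthalen-1-yl]ethyl}-5-[(triethylsilyl)oxy]hepta-2,6-dien-1-ol | CC1=C(CC/C(CO)=C\C[C@@H](O[Si](CC)(CC)CC)C(=C)CO[Si](C)(C)C(C)(C)C)[C@@]2(C)CCCC(C)(C)[C@@H]2CC1 | intermediate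
35 | (2E,5R)-6-{[(tert-butyldimethylsilyl)oxy]methyl}-2-{2-[(4aS,8aS)-2,5,5,8a-tetramethyl-3,4,4a,5,6,7,8,8a-octahydronaphthalen-1-yl]ethyl}-5-[(triethylsilyl)oxy]hepta-2,6-dienal | CC1=C(CC/C(C=O)=C\C[C@@H](O[Si](CC)(CC)CC)C(=C)CO[Si](C)(C)C(C)(C)C)[C@@]2(C)CCCC(C)(C)[C@@H]2CC1 | intermediate
36 | (2E,5R)-6-{[(tert-butyldimethylsilyl)oxy]methyl}-5-hydroxy-2-{2-[(4aS,8aS)-2,5,5,8a-tetramethyl-3,4,4a,5,6,7,8,8a-octahydronaphthalen-1-yl]ethyl}hepta-2,6-dienal | CC1=C(CC/C(C=O)=C\C[C@@H](O)C(=C)CO[Si](C)(C)C(C)(C)C)[C@@]2(C)CCCC(C)(C)[C@@H]2CC1 | intermediate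
37 | (3R,5E)-2-{[(tert-butyldimethylsilyl)oxy]methyl}-6-formyl-8-[(4aS,8aS)-2,5,5,8a-tetramethyl-3,4,4a,5,6,7,8,8a-octahydronaphthalen-1-yl]octa-1,5-dien-3-yl prop-2-enoate | CC1=C(CC/C(C=O)=C\C[C@@H](OC(=O)C=C)C(=C)CO[Si](C)(C)C(C)(C)C)[C@@]2(C)CCCC(C)(C)[C@@H]2CC1 | intermediate
38 | (2E)-4-[(2R)-3-{[(tert-butyldimethylsilyl)oxy]methyl}-5-oxo-2,5-dihydrofuran-2-yl]-2-{2-[(4aS,8aS)-2,5,5,8a-tetramethyl-3,4,4a,5,6,7,8,8a-octahydronaphthalen-1-yl]ethyl}but-2-enal | CC1=C(CC/C(C=O)=C\C[C@H]2OC(=O)C=C2CO[Si](C)(C)C(C)(C)C)[C@@]2(C)CCCC(C)(C)[C@@H]2CC1 | intermediate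
39 | (2E)-4-[(2R)-3-(hydroxymethyl)-5-oxo-2,5-dihydrofuran-2-yl]-2-{2-[(4aS,8aS)-2,5,5,8a-tetramethyl-3,4,4a,5,6,7,8,8a-octahydronaphthalen-1-yl]ethyl}but-2-enal | CC1=C(CC/C(C=O)=C\C[C@H]2OC(=O)C=C2CO)[C@@]2(C)CCCC(C)(C)[C@@H]2CC1 | target

**Step count and risks**

Total step count: 21. Longest linear sequence: 16 steps (steps 1–10 and 16–21); the alkynol branch (steps 11–15) joins at step 16.

Steps most likely to fail:

1. Step 9 (proposed new method). The cycloaddition may stall because the new C5–C10 bond must form at a fully substituted diene terminus next to the gem-dimethyl carbon, leaving time for iminium hydrolysis and diene isomerisation, and the catalyst may not distinguish the faces of so hindered an iminium ion. The fallback replaces catalyst control by auxiliary control with Lewis acid activation. It sets out from aldehyde 13, which is olefinated (LiCl, i-Pr2NEt, MeCN) with diethyl {2-[(4S)-4-benzyl-2-oxo-1,3-oxazolidin-3-yl]-2-oxoethyl}phosphonate to the N-enoyl oxazolidinone (4S)-4-benzyl-3-[(2E,8E)-9-(2-chloroethyl)-4,4,8,10-tetramethylundeca-2,8,10-trienoyl]-1,3-oxazolidin-2-one F1. Me2AlCl (1.4 equiv, CH2Cl2, −30 °C → rt) chelates both carbonyl groups, and the known auxiliary-controlled intramolecular Diels–Alder reaction of trienimides should give, by addition to the C5 face remote from the benzyl group, the trans-fused imide (4S)-4-benzyl-3-{[(1S,4aS,8aS)-4-(2-chloroethyl)-3,4a,8,8-tetramethyl-1,2,4a,5,6,7,8,8a-octahydronaphthalen-1-yl]carbonyl}-1,3-oxazolidin-2-one F2. LiBH4 (THF, MeOH, 0 °C) then releases the primary alcohol [(1S,4aS,8aS)-4-(2-chloroethyl)-3,4a,8,8-tetramethyl-1,2,4a,5,6,7,8,8a-octahydronaphthalen-1-yl]methanol F3, and periodinane oxidation (DMP, CH2Cl2) comes back to the route at aldehyde 20.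

2. Step 16. The Grignard reagent may be lost by protonation if alkoxide formation is incomplete or by Wurtz coupling during its slow formation from the chloride, and a sluggish addition of the bulky reagent may erode the anti selectivity. The fallback separates alkene construction from C–C coupling. It sets out from alkynol 30, which undergoes hydroxyl-directed ruthenium-catalysed trans-hydrostannation ([Cp*RuCl]4 cat., Bu3SnH, CH2Cl2) to the alkenylstannane (2Z,5R)-6-{[(tert-butyldimethylsilyl)oxy]methyl}-2-(tributylstannyl)-5-[(triethylsilyl)oxy]hepta-2,6-dien-1-ol F4. Iododestannylation (I2, CH2Cl2, 0 °C) gives the alkenyl iodide (2Z,5R)-6-{[(tert-butyldimethylsilyl)oxy]methyl}-2-iodo-5-[(triethylsilyl)oxy]hepta-2,6-dien-1-ol F5. Grignard reagent 31 is transmetalated with ZnCl2 to the alkylzinc reagent chloro{2-[(4aS,8aS)-2,5,5,8a-tetramethyl-3,4,4a,5,6,7,8,8a-octahydronaphthalen-1-yl]ethyl}zinc F6, and Negishi coupling with F5 (Pd(dppf)Cl2, THF, rt), which goes with retention, comes back to the route at allylic alcohol 34.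

3. Step 10. CO extrusion from the hindered secondary aldehyde may be incomplete, and β-hydride elimination from the alkylrhodium hydride may give ring olefins instead of the methylene. The fallback removes the carbon by radical decarboxylation. It sets out from aldehyde 20, which is oxidised (NaClO2, NaH2PO4, 2-methylbut-2-ene, t-BuOH/H2O) to the carboxylic acid (1S,4aS,8aS)-4-(2-chloroethyl)-3,4a,8,8-tetramethyl-1,2,4a,5,6,7,8,8a-octahydronaphthalene-1-carboxylic acid F7. Coupling with N-hydroxypyridine-2-thione (DCC, CH2Cl2, dark) gives the O-acyl thiohydroxamate 2-thioxopyridin-1(2H)-yl (1S,4aS,8aS)-4-(2-chloroethyl)-3,4a,8,8-tetramethyl-1,2,4a,5,6,7,8,8a-octahydronaphthalene-1-carboxylate F8, and Barton reductive decarboxylation (t-BuSH, hν, benzene) comes back to the route at chloride 21.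

Further compounds
F1 | step 9 | (4S)-4-benzyl-3-[(2E,8E)-9-(2-chloroethyl)-4,4,8,10-tetramethylundeca-2,8,10-trienoyl]-1,3-oxazolidin-2-one | O=C(/C=C/C(C)(C)CCC/C(C)=C(\CCCl)C(C)=C)N1[C@@H](Cc2ccccc2)COC1=O
F2 | step 9 | (4S)-4-benzyl-3-{[(1S,4aS,8aS)-4-(2-chloroethyl)-3,4a,8,8-tetramethyl-1,2,4a,5,6,7,8,8a-octahydronaphthalen-1-yl]carbonyl}-1,3-oxazolidin-2-one | CC1=C(CCCl)[C@@]2(C)CCCC(C)(C)[C@@H]2[C@@H](C(=O)N3[C@@H](Cc4ccccc4)COC3=O)C1
F3 | step 9 | [(1S,4aS,8aS)-4-(2-chloroethyl)-3,4a,8,8-tetramethyl-1,2,4a,5,6,7,8,8a-octahydronaphthalen-1-yl]methanol | CC1=C(CCCl)[C@@]2(C)CCCC(C)(C)[C@@H]2[C@@H](CO)C1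
F4 | step 16 | (2Z,5R)-6-{[(tert-butyldimethylsilyl)oxy]methyl}-2-(tributylstannyl)-5-[(triethylsilyl)oxy]hepta-2,6-dien-1-ol | OC/C([Sn](CCCC)(CCCC)CCCC)=C/C[C@@H](O[Si](CC)(CC)CC)C(=C)CO[Si](C)(C)C(C)(C)C
F5 | step 16 | (2Z,5R)-6-{[(tert-butyldimethylsilyl)oxy]methyl}-2-iodo-5-[(triethylsilyl)oxy]hepta-2,6-dien-1-ol | OC/C(I)=C/C[C@@H](O[Si](CC)(CC)CC)C(=C)CO[Si](C)(C)C(C)(C)C
F6 | step 16 | chloro{2-[(4aS,8aS)-2,5,5,8a-tetramethyl-3,4,4a,5,6,7,8,8a-octahydronaphthalen-1-yl]ethyl}zinc | CC1=C(CC[Zn]Cl)[C@@]2(C)CCCC(C)(C)[C@@H]2CC1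
F7 | step 10 | (1S,4aS,8aS)-4-(2-chloroethyl)-3,4a,8,8-tetramethyl-1,2,4a,5,6,7,8,8a-octahydronaphthalene-1-carboxylic acid | CC1=C(CCCl)[C@@]2(C)CCCC(C)(C)[C@@H]2[C@@H](C(=O)O)C1
F8 | step 10 | 2-thioxopyridin-1(2H)-yl (1S,4aS,8aS)-4-(2-chloroethyl)-3,4a,8,8-tetramethyl-1,2,4a,5,6,7,8,8a-octahydronaphthalene-1-carboxylate | CC1=C(CCCl)[C@@]2(C)CCCC(C)(C)[C@@H]2[C@@H](C(=O)On3ccccc3=S)C1
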